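**Strategy.** The target gibberellin carries its C19 and C20 carboxyls 1,3-diaxially on ring A. Both are hidden as the C19–C20 bond of a cyclopentanone, so ring A can be closed at C3–C4 by an intramolecular Mukaiyama aldol of a regiodefined silyl enol ether (C4=C19) onto a C3 aldehyde hung from C10. The precursor is a benzo-fused diquinane; closure gives a bicyclo[3.2.1]octanone whose bridge forces the C4 quaternary centre and whose open transition state sets the 3β-hydroxyl, both relayed from the catalytically set C10. Diketone cleavage then frees the diacid; Birch reduction (ring C), conjugate propargylation and ketyl–alkyne closure (ring D) finish the skeleton.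

Key step: step 7

Remarks on the chemistry:
- Gibberellane numbering (C1–C20, rings A–D, α/β as in the usual gibberellin drawing) is used for all intermediates; in 13 and 14, C19 and C20 are bonded to each other.
- Assumption: the (R,R)-Trost ligand is written for step 2; the sense of induction on this enolate is not certain, and the antipodal ligand is used if the opposite enantiomer of 4 results.
- Compounds 1 and 2 and all reagents (allyl acetate, CH2=C=CHSnBu3, SmI2 in THF) are taken to be commercial.

Step 1
Reactants: 1 3-ethoxy-2-methylcyclopent-2-en-1-one; 2 (2-bromo-5-methoxyphenyl)acetic acid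
Product: 3 [2-(4-ethoxy-3-methyl-2-oxocyclopent-3-en-1-yl)-5-methoxyphenyl]acetic acid (racemic)
Conditions: Pd(OAc)2 (5 mol %), XPhos (10 mol %), LiN(SiMe3)2 (3.3 equiv), THF, 65 °C; cold dilute aq. HCl work-up
Reagents that add atoms: none
Why: Palladium-catalysed α′-arylation of a vinylogous ester enolate (Buchwald–Hartwig-type ketone arylation) should form the C9–C10 bond, because kinetic deprotonation occurs only at the C10 methylene, the arylacetic acid is masked as its inert lithium carboxylate and the more acidic α-aryl product is stored as its enolate, so that C10 is formed racemic and is re-enolized in step 2.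

Step 2
Reactants: 3 [2-(4-ethoxy-3-methyl-2-oxocyclopent-3-en-1-yl)-5-methoxyphenyl]acetic acid
Product: 4 {2-[(1R)-4-ethoxy-3-methyl-2-oxo-1-(prop-2-en-1-yl)cyclopent-3-en-1-yl]-5-methoxyphenyl}acetic acid
Conditions: LiN(SiMe3)2 (2.1 equiv), THF, −78 °C; allyl acetate (1.05 equiv), [Pd(η3-C3H5)Cl]2 (2.5 mol %), (R,R)-DACH-phenyl Trost ligand (6 mol %), −20 °C; cold dilute aq. HCl work-up
Reagents that add atoms: allyl acetate, C=CCOC(C)=O
Why: Trost asymmetric allylic alkylation of a tetrasubstituted α-aryl ketone enolate should set the C10 quaternary centre, the only stereocentre of the route set by a catalyst, through face selection by the chiral π-allyl palladium complex, while the carboxylate α-methylene is not deprotonated by the amide base and any allyl carboxylate formed is re-ionized by the catalyst.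

Step 3
Reactants: 4 {2-[(1R)-4-ethoxy-3-methyl-2-oxo-1-(prop-2-en-1-yl)cyclopent-3-en-1-yl]-5-methoxyphenyl}acetic acid
Product: 7 methyl {5-methoxy-2-[(1S)-3-methyl-4-oxo-1-(prop-2-en-1-yl)cyclopent-2-en-1-yl]phenyl}acetate, via allylic alcohol 5 (not isolated), via enone acid 6 (not isolated)
Conditions: i-Bu2AlH (3 equiv), CH2Cl2, −78 °C; then HCl, MeOH/H2O (20:1), 50 °C
Reagents that add atoms: methanol, CO
Why: Stork–Danheiser transposition (1,2-reduction of the vinylogous ester, then acid-induced loss of ethanol from the allylic alcohol) should give the 4,4-disubstituted 2-methylcyclopentenone while methanolic HCl esterifies the unhindered arylacetic acid (Fischer esterification), the aluminium carboxylate resisting reduction at −78 °C and C10 staying untouched.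

Step 4
Reactants: 7 methyl {5-methoxy-2-[(1S)-3-methyl-4-oxo-1-(prop-2-en-1-yl)cyclopent-2-en-1-yl]phenyl}acetate
Product: 9 methyl 6-methoxy-1-methyl-3a-(prop-2-en-1-yl)-2-[tri(propan-2-yl)silyloxy]-3,3a,8,8a-tetrahydrocyclopenta[a]indene-8-carboxylate (cis-fused; H-8 trans to H-8a), via potassium enolate 8 (not isolated)
Conditions: KN(SiMe3)2 (1.05 equiv), THF, −78 to −40 °C; then i-Pr3SiOTf (1.2 equiv), −78 to 0 °C
Reagents that add atoms: triisopropylsilyl trifluoromethanesulfonate, CC(C)[Si](OS(=O)(=O)C(F)(F)F)(C(C)C)C(C)C; potassium bis(trimethylsilyl)amide, C[Si](C)(C)[N-][Si](C)(C)C.[K+] (potassium of 8 only)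
Why: Intramolecular Michael addition (5-exo-trig) of the arylacetate enolate to C5 should close ring B, necessarily cis to the aryl-bearing C10 (cis-diquinane) and with the epimerizable ester on the convex face trans to C4, and the C4 enolate thus generated regiospecifically is silylated on oxygen in the cold, before proton transfer from the benzylic C6–H can relocate it.

Step 5
Reactants: 9 methyl 6-methoxy-1-methyl-3a-(prop-2-en-1-yl)-2-[tri(propan-2-yl)silyloxy]-3,3a,8,8a-tetrahydrocyclopenta[a]indene-8-carboxylate
Product: 11 methyl 3a-(3-hydroxypropyl)-6-methoxy-1-methyl-2-[tri(propan-2-yl)silyloxy]-3,3a,8,8a-tetrahydrocyclopenta[a]indene-8-carboxylate, via alkylborane 10 (not isolated)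
Conditions: 9-BBN-H, THF, 0 to 25 °C; then NaBO3·4H2O, H2O, 25 °C
Reagents that add atoms: sodium perborate, [Na+].[O-]OB=O; 9-borabicyclo[3.3.1]nonane, [H]B1C2CCCC1CCC2 (boron and cyclooctanediyl of 10 only)
Why: Anti-Markovnikov hydroboration–oxidation of the terminal alkene with the bulky borane should leave the tetrasubstituted enol ether and the ester untouched and forms no stereocentre.

Step 6
Reactants: 11 methyl 3a-(3-hydroxypropyl)-6-methoxy-1-methyl-2-[tri(propan-2-yl)silyloxy]-3,3a,8,8a-tetrahydrocyclopenta[a]indene-8-carboxylate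
Product: 12 methyl 6-methoxy-1-methyl-3a-(3-oxopropyl)-2-[tri(propan-2-yl)silyloxy]-3,3a,8,8a-tetrahydrocyclopenta[a]indene-8-carboxylate
Conditions: Dess–Martin periodinane, pyridine, CH2Cl2, 0 °C
Reagents that add atoms: none
Why: Dess–Martin oxidation of the primary alcohol to the C3 aldehyde proceeds under buffered conditions that should leave the silyl enol ether intact.

Step 7
Reactants: 12 methyl 6-methoxy-1-methyl-3a-(3-oxopropyl)-2-[tri(propan-2-yl)silyloxy]-3,3a,8,8a-tetrahydrocyclopenta[a]indene-8-carboxylate
Product: 13 ring-C-aromatic bridged ketol (ring A closed; C4–C19(=O)–C20H2–C10 bridge; 3β-hydroxy; 7-methyl ester)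
Conditions: BF3·OEt2 (1.2 equiv), CH2Cl2, −78 °C; aq. NaHCO3
Reagents that add atoms: none
Why: BF3 activates the C3 aldehyde and the C4 terminus of the C4=C19 silyl enol ether attacks it, after which fluoride removes the silyl group and work-up frees the β-hydroxy ketone. The closest known reaction type is the Lewis-acid-mediated intramolecular Mukaiyama aldol cyclization of formyl-tethered silyl enol ethers to bridged ketols. Ring A closes in a 6-(enolexo)-exo-trig mode and the product is a bicyclo[3.2.1]octan-6-one. C4 is controlled by the ring system, since the chain on C10 can reach only the exo face of the cis-fused cyclopentene, so C19 ends axial and cis to C20 and the methyl group equatorial. C3 is controlled by the open transition state, in which the BF3-bound oxygen lies antiperiplanar to the C4=C19 bond and away from the bulky silyloxy group, which places the hydroxyl axial (3β). The step needs regioselectivity for C4 over C20, secured because the enol ether was fixed in step 4, and facial selectivity at the aldehyde, secured by the steric and dipolar bias just described.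

Step 8
Reactants: 13 ring-C-aromatic bridged ketol
Product: 14 ring-C-aromatic bridged 19,20-dione (3β-hydroxy; 7-methyl ester)
Conditions: SeO2, 1,4-dioxane/H2O, 100 °C
Reagents that add atoms: selenium dioxide, O=[Se]=O
Why: Riley oxidation should convert the only enolizable position of the ketone (C20, since C4 is quaternary) into a carbonyl, as in the conversion of camphor into camphorquinone, and leaves C3 untouched.

Step 9
Reactants: 14 ring-C-aromatic bridged 19,20-dione
Product: 16 ring-C-aromatic 3β-hydroxy-13-methoxy-7,19,20-trioic acid, via diacid ester 15 (not isolated)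
Conditions: 30% H2O2, NaHCO3, THF/H2O, 0 to 25 °C; then LiOH, 40 °C; aq. HCl work-up
Reagents that add atoms: hydrogen peroxide, OO; lithium hydroxide, [Li+].[OH-]
Why: Oxidative cleavage of the α-diketone by hydroperoxide (Baeyer–Villiger-type addition and fragmentation) should open the C19–C20 bond to the cis-1,3-diaxial diacid under bicarbonate buffering that avoids retro-aldol cleavage of C3–C4, and LiOH then saponifies the C7 ester with C6 kept in its more stable configuration trans to C4.

Step 10
Reactants: 16 ring-C-aromatic 3β-hydroxy-13-methoxy-7,19,20-trioic acid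
Product: 18 tricyclic enone triacid (C13 ketone conjugated to C14=C8; H-9 β; 3β-hydroxy), via dihydroanisole 17 (not isolated)
Conditions: Li, NH3(l), THF, t-BuOH, −78 to −33 °C; NH4Cl; then 2 M HCl, THF, 25 °C
Reagents that add atoms: water, O
Why: Birch reduction of the 3,4-dialkylanisole (carboxylates and the alkoxide are inert) should give the 2,5-dihydroanisole with the tetrasubstituted C8=C9 bond, and acid hydrolysis with conjugation, as in the 19-norsteroid series, gives the C13 enone with C9 protonated on the β-face, anti to the axial C20 carboxyl.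

Step 11
Reactants: 18 tricyclic enone triacid
Product: 19 tricyclic enone trimethyl ester
Conditions: Me3SiCHN2, MeOH/toluene, 0 °C
Reagents that add atoms: (trimethylsilyl)diazomethane, C[Si](C)(C)C=[N+]=[N-]
Why: Esterification with (trimethylsilyl)diazomethane should work on the hindered tertiary acids and needs no base, so the β-hydroxy acid unit is not exposed to retro-aldol conditions.

Step 12
Reactants: 19 tricyclic enone trimethyl ester
Product: 20 8β-(prop-2-yn-1-yl) 13-ketone trimethyl ester (rings B and C cis-fused)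
Conditions: CH2=C=CHSnBu3 (2 equiv), TiCl4 (2.5 equiv), CH2Cl2, −78 °C
Reagents that add atoms: tributyl(propa-1,2-dien-1-yl)stannane, C=C=C[Sn](CCCC)(CCCC)CCCC
Why: Lewis-acid-mediated conjugate propargylation with an allenylstannane (SE2′, Sakurai-type) should deliver the propargyl group to C8 on the face of H-9 and give the cis-fused hydrindanone, which sets the C8 quaternary centre with C15 β.

Step 13
Reactants: 20 8β-(prop-2-yn-1-yl) 13-ketone trimethyl ester
Product: 21 trimethyl ent-3α,13-dihydroxygibberell-16-ene-7,19,20-trioate (trimethyl ester of the target gibberellin)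
Conditions: SmI2 (3 equiv), HMPA, t-BuOH (2 equiv), THF, 25 °C
Reagents that add atoms: none
Why: SmI2-mediated ketyl–alkyne reductive cyclization (5-exo-dig) should form ring D with the bridgehead 13-hydroxyl and the exocyclic C16 methylene in one step, the C13 configuration being fixed by the bicyclo[3.2.1]octane geometry.

Step 14
Reactants: 21 trimethyl ent-3α,13-dihydroxygibberell-16-ene-7,19,20-trioate
Product: 22 ent-3α,13-dihydroxygibberell-16-ene-7,19,20-trioic acid (the target gibberellin; 3β-hydroxyl in the usual drawing)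
Conditions: n-PrSH (excess), LiH, HMPA, 25 °C; then aq. HCl
Reagents that add atoms: none
Why: SN2 demethylation of the three methyl esters by thiolate, the standard non-hydrolytic cleavage of hindered gibberellin esters, avoids hydroxide and excess hydride and should therefore leave the 3β-hydroxy acid unit and the acid-sensitive 13-hydroxy-16-ene unit intact.

**Compound list**

1 | 3-ethoxy-2-methylcyclopent-2-en-1-one | CCOC1=C(C)C(=O)CC1 | starting material
2 | (2-bromo-5-methoxyphenyl)acetic acid | COc1ccc(Br)c(CC(=O)O)c1 | starting material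
3 | [2-(4-ethoxy-3-methyl-2-oxocyclopent-3-en-1-yl)-5-methoxyphenyl]acetic acid, racemic | CCOC1=C(C)C(=O)C(C1)c1ccc(OC)cc1CC(=O)O | intermediate
4 | {2-[(1R)-4-ethoxy-3-methyl-2-oxo-1-(prop-2-en-1-yl)cyclopent-3-en-1-yl]-5-methoxyphenyl}acetic acid | CCOC1=C(C)C(=O)[C@](CC=C)(C1)c1ccc(OC)cc1CC(=O)O | intermediate
5 | {2-[4-ethoxy-2-hydroxy-3-methyl-1-(prop-2-en-1-yl)cyclopent-3-en-1-yl]-5-methoxyphenyl}acetic acid, quaternary centre as in 4, both carbinol epimers | CCOC1=C(C)C(O)[C@](CC=C)(C1)c1ccc(OC)cc1CC(=O)O | intermediate (not isolated)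
6 | {5-methoxy-2-[(1S)-3-methyl-4-oxo-1-(prop-2-en-1-yl)cyclopent-2-en-1-yl]phenyl}acetic acid | CC1=C[C@](CC=C)(CC1=O)c1ccc(OC)cc1CC(=O)O | intermediate (not isolated)
7 | methyl {5-methoxy-2-[(1S)-3-methyl-4-oxo-1-(prop-2-en-1-yl)cyclopent-2-en-1-yl]phenyl}acetate | CC1=C[C@](CC=C)(CC1=O)c1ccc(OC)cc1CC(=O)OC | intermediate
8 | potassium enolate (C4=C19–O−) of the cis-fused Michael adduct of 7 | COc1ccc2c(c1)[C@@H](C(=O)OC)[C@@H]1C(C)=C([O-])C[C@]21CC=C.[K+] | intermediate (not isolated)
9 | methyl 6-methoxy-1-methyl-3a-(prop-2-en-1-yl)-2-[tri(propan-2-yl)silyloxy]-3,3a,8,8a-tetrahydrocyclopenta[a]indene-8-carboxylate, cis ring fusion, H-8 trans to H-8a | COc1ccc2c(c1)[C@@H](C(=O)OC)[C@@H]1C(C)=C(O[Si](C(C)C)(C(C)C)C(C)C)C[C@]21CC=C | intermediate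
10 | B-alkyl-9-borabicyclo[3.3.1]nonane from 9 (boron on the terminal carbon of the former allyl group) | COc1ccc2c(c1)[C@@H](C(=O)OC)[C@@H]1C(C)=C(O[Si](C(C)C)(C(C)C)C(C)C)C[C@]21CCCB1C2CCCC1CCC2 | intermediate (not isolated)
11 | 3a-(3-hydroxypropyl) analogue of 9 | COc1ccc2c(c1)[C@@H](C(=O)OC)[C@@H]1C(C)=C(O[Si](C(C)C)(C(C)C)C(C)C)C[C@]21CCCO | intermediate
12 | 3a-(3-oxopropyl) analogue of 9 (C3 aldehyde) | COc1ccc2c(c1)[C@@H](C(=O)OC)[C@@H]1C(C)=C(O[Si](C(C)C)(C(C)C)C(C)C)C[C@]21CCC=O | intermediate
13 | bridged ketol: anisole ring C (13-OMe), ring B cis-fused to the cyclopentanone C4–C5–C10–C20H2–C19(=O), ring A closed as a bicyclo[3.2.1]octan-6-one; 3β-OH (axial, anti to C19), 4-CH3 β, H-5 β, 6β-CO2CH3 | COc1ccc2c(c1)[C@@H](C(=O)OC)[C@H]1[C@@]23CC[C@H](O)[C@@]1(C)C(=O)C3 | intermediate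
14 | 19,20-dione of 13 | COc1ccc2c(c1)[C@@H](C(=O)OC)[C@H]1[C@@]23CC[C@H](O)[C@@]1(C)C(=O)C3=O | intermediate
15 | ring-C-aromatic 3β-hydroxy-13-methoxy 19,20-dioic acid 7-methyl ester (C19–C20 cleaved; both carboxyls α, cis-diaxial on ring A) | COc1ccc2c(c1)[C@@H](C(=O)OC)[C@H]1[C@@]2(C(=O)O)CC[C@H](O)[C@@]1(C)C(=O)O | intermediate (not isolated)
16 | ring-C-aromatic 3β-hydroxy-13-methoxy-7,19,20-trioic acid | COc1ccc2c(c1)[C@@H](C(=O)O)[C@H]1[C@@]2(C(=O)O)CC[C@H](O)[C@@]1(C)C(=O)O | intermediate
17 | 2,5-dihydroanisole triacid (enol ether C12=C13(OMe), C8=C9, C11 and C14 as CH2) | COC1=CCC2=C(C1)[C@@H](C(=O)O)[C@H]1[C@@]2(C(=O)O)CC[C@H](O)[C@@]1(C)C(=O)O | intermediate (not isolated)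
18 | tricyclic enone triacid (rings A–C; C13 ketone, C14=C8, H-9 β, 3β-OH, 7-, 19- and 20-CO2H) | O=C1CC[C@@H]2C(=C1)[C@@H](C(=O)O)[C@H]1[C@@]2(C(=O)O)CC[C@H](O)[C@@]1(C)C(=O)O | intermediate
19 | trimethyl ester of 18 | O=C1CC[C@@H]2C(=C1)[C@@H](C(=O)OC)[C@H]1[C@@]2(C(=O)OC)CC[C@H](O)[C@@]1(C)C(=O)OC | intermediate
20 | 8β-(prop-2-yn-1-yl) 13-ketone trimethyl ester (C15 and H-9 both β) | O=C1CC[C@@H]2[C@](CC#C)(C1)[C@@H](C(=O)OC)[C@H]1[C@@]2(C(=O)OC)CC[C@H](O)[C@@]1(C)C(=O)OC | intermediate
21 | trimethyl ent-3α,13-dihydroxygibberell-16-ene-7,19,20-trioate (trimethyl ester of the target gibberellin) | C=C1C[C@]23C[C@@]1(O)CC[C@H]2[C@]1(C(=O)OC)CC[C@H](O)[C@@](C)(C(=O)OC)[C@H]1[C@@H]3C(=O)OC | intermediate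
22 | ent-3α,13-dihydroxygibberell-16-ene-7,19,20-trioic acid (the target gibberellin; 3β-hydroxyl in the usual drawing) | C=C1C[C@]23C[C@@]1(O)CC[C@H]2[C@]1(C(=O)O)CC[C@H](O)[C@@](C)(C(=O)O)[C@H]1[C@@H]3C(=O)O | target

**Totals.** 14 steps; the longest linear sequence is 14 steps (from 1 or 2 to 22).

**Steps most likely to fail**

Step 2. Enantio-discrimination at the hindered, ortho-substituted α-aryl enolate may be insufficient. The fallback sets out from 3 and returns at 4. Compound 3 is allylated without a chiral catalyst (LiN(SiMe3)2, allyl bromide, THF, −78 °C) to the racemic allylated acid F1. The free carboxyl group then serves for a classical resolution: the 1-phenylethylammonium salt F2 of the wanted enantiomer, formed with the amine of the appropriate handedness, is crystallized (ethyl acetate/propan-2-ol) and acidified (aq. HCl) to give 4.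

Step 7. Facial selectivity at the aldehyde may be poor if chelation erodes the open transition state, so that the 3α-epimer forms beside 13. The fallback sets out from 12 and returns at 13. The closure is run as in step 7 and the product is taken on as the mixture of 13 and the 3α-ketol F3. Dess–Martin oxidation converges both on the single 3,19-dione F4. KB(s-Bu)3H (THF, −78 °C, cold quench) then reduces the less hindered C3 cyclohexanone from the equatorial side to the axial 3β-alcohol 13, so that C3 rests on hydride delivery instead of on the aldol.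

Step 8. Enolization of the hindered bridged ketone may be slow, and oxidation may compete at the benzylic C6–H. The fallback sets out from 13 and returns at 15. Soft enolization (Me3SiOTf, Et3N, CH2Cl2, 0 °C) gives the bis-silyl compound F5 (3-OSiMe3 and the C19=C20 enol ether, the only one possible). Ozonolysis (O3, CH2Cl2/MeOH, −78 °C; Me2S; aqueous work-up) cleaves the enol ether to the 19-acid 20-aldehyde F6. Pinnick oxidation (NaClO2, NaH2PO4, 2-methylbut-2-ene, t-BuOH/H2O) gives 15, which is saponified as in the second stage of step 9.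

**Further compounds**

F1 | step 2 | racemic {2-[4-ethoxy-3-methyl-2-oxo-1-(prop-2-en-1-yl)cyclopent-3-en-1-yl]-5-methoxyphenyl}acetic acid | CCOC1=C(C)C(=O)C(CC=C)(C1)c1ccc(OC)cc1CC(=O)O
F2 | step 2 | 1-phenylethylammonium salt of 4 (the cation, a single enantiomer, is drawn without its stereodescriptor) | CCOC1=C(C)C(=O)[C@](CC=C)(C1)c1ccc(OC)cc1CC(=O)[O-].CC([NH3+])c1ccccc1
F3 | step 7 | 3α-epimer of ketol 13 | COc1ccc2c(c1)[C@@H](C(=O)OC)[C@H]1[C@@]23CC[C@@H](O)[C@@]1(C)C(=O)C3
F4 | step 7 | 3,19-dione (3-oxo analogue of 13) | COc1ccc2c(c1)[C@@H](C(=O)OC)[C@H]1[C@@]23CCC(=O)[C@@]1(C)C(=O)C3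
F5 | step 8 | bis(trimethylsilyl) derivative of 13 (3-OSiMe3; C19(OSiMe3)=C20 enol ether) | COc1ccc2c(c1)[C@@H](C(=O)OC)[C@H]1[C@@]23CC[C@H](O[Si](C)(C)C)[C@@]1(C)C(O[Si](C)(C)C)=C3
F6 | step 8 | ring-C-aromatic 3β-hydroxy-20-oxo-19-oic acid 7-methyl ester (C19 acid, C20 aldehyde) | COc1ccc2c(c1)[C@@H](C(=O)OC)[C@H]1[C@@]2(C=O)CC[C@H](O)[C@@]1(C)C(=O)O
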